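The runs are simulated on assumed constants.

- At the first reading, 0.500 h, the theta run already holds 6% Ze.Gu, so I follow its rate, not its amounts.

| setting | eta | theta | flask |
|---|---|---|---|
| Wu | 0.10 M | 0.10 M | 0.10 M |
| Gu | 0.047 M | 0.11 M | 0.0700 M |
| remark | run made earlier | run made earlier |  |
| time |  |  | 4.0 h |

| run | time / h | Ze.Gu / % | Ze / % |
|---|---|---|---|
| eta | 0.500 | 3 | 34 |
| eta | 1.00 | 3 | 53 |
| eta | 1.50 | 4 | 62 |
| eta | 2.00 | 7 | 64 |
| eta | 2.50 | 7 | 72 |
| eta | 3.00 | 6 | 72 |
| theta | 0.500 | 6 | 32 |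
| theta | 1.00 | 11 | 48 |
| theta | 1.50 | 11 | 57 |
| theta | 2.00 | 14 | 64 |
| theta | 2.50 | 13 | 70 |
| theta | 3.00 | 12 | 67 |

(scatter of a reading: 1.5 percentage points)

- percent here means Wu units held: one Gy counts as two
- Wu is a solid; its amount is given per volume of the solution
- candidate steps: Wu <-> Ze; Ze + Gu -> Ze.Gu; Gu -> Dz; Gu <-> Xo; 2 Wu -> Gy
- at the start none of Wu is in solution
- Ze means what is dissolved; the solid is not counted in it

1. Ze.Gu at 4.0 h, in percent of the Wu charged
2. concentration of Ze in solution at 4.0 h, in percent of saturation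

- In the theta run, Ze.Gu grows by 0.110 h⁻¹ of the Wu charged in the first hour and 0.0300 h⁻¹ in the second, so it slows by a rough factor of 3.67.
- Ze pushes the other way, rising by a factor of 1.78 from 0.500 h to 1.50 h. If capture goes with Ze times Gu, Gu falls by a factor of about 6.53 in that hour.
- So the rate dies away within the readings, and the plateau they show is roughly a ratio. I divide the capture rate by the loss rate of Gu. If both rates go with the Gu present and Ze is taken as level, time and the Gu charge drop out of that ratio. This is a rough step for the span of the readings, since Ze still climbs while Gu is consumed. Ze reads 64% in eta and 64% in theta at 2.00 h.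
- The late readings give 14.2% in eta and 11.8% in theta. Their mean, 13.0%, is my capture share, a selectivity: Ze.Gu held at the late readings per Gu charged. For this flask I reckon 9.10% of the Wu charged.
- The forecast gives 9.3%, a little above mine, and 96% of saturation, on this ground: “The plateau scales about linearly with Gu charge”.
- The flask gives 8.74% and 99.1% of saturation, so its capture share at 4.0 h is 12.5%. That share belongs to these hours: left until 40.0 h, this flask holds 13.6% Ze.Gu.

    Wu ⇌ Ze, rate k1*(cs1 - [Ze]) while solid is left; crystals form when [Ze] > cs1 (solubility = 0.0730 M, k = 3.67 × 10⁻⁴ s⁻¹)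
    Ze + Gu → Ze.Gu (k = 0.00312 L mol⁻¹ s⁻¹)
    Gu → Dz (k = 3.85 × 10⁻⁴ s⁻¹)
    Gu ⇌ Xo (K = 15.0, k = 1.91 × 10⁻⁴ s⁻¹)
    2 Wu → Gy (k = 4.49 × 10⁻⁵ L mol⁻¹ s⁻¹)

- At 4.00 h in this flask, the half-life of Gu by passing into Dz is 0.50 h, while that of Ze by passing into Ze.Gu is 8.8 d, far longer. Gu, the limiting reagent, stands at 0.418% of its charge, and Ze at 72.3% of the Wu charged.
- A neighbour flask with 0.12 M of Gu: the capture share gives 15.6%, and the computed result is 14.5%.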